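**Plan**

- Cuts, in retrosynthetic order: the four O–CH2OCH3 bonds; the C3–C4 bond of the pyranone ring (O1, C2, C3, C4, C4a, C8a); the O1–C2 ether bond; in ring B the O4'–CH3 bond and the C5'–C(CH3)2 bond, the latter traced back to a prenyl ether on O4'.
- Enabling feature: C3 carries OH and the aryl ring B and sits next to the C4 ketone. This tertiary alpha-ketol is the mark of an acyl anion at C4 (an aldehyde on ring A) adding to an aryl ketone at C3.
- Forward, ring B: gallacetophenone is prenylated on O4', protected, rearranged so that the 1,1-dimethylallyl group arrives on C5', methylated on O4' and brominated on the acetyl carbon.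
- Forward, assembly: the ring A salicylaldehyde is joined through O1–C2, the pyranone ring is closed last, and the protecting groups are then removed. Both benzene rings are bought.
- Stereochemistry: the only stereocenter, C3 (R), is set in the ring closure by a chiral triazolylidene catalyst. As a quaternary carbinol it cannot epimerise by enolisation afterwards.

Key step: step 8

Remarks on the chemistry:
- Locants C2 to C8a refer to the chroman-4-one of the target and primed locants to its pendant aryl ring (ring B); ring A is the benzo ring of the chromanone.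
- Assumption: the (5aR,10bS) antipode of the aminoindanol-derived triazolium salt, made from (1S,2R)-1-amino-2-indanol, is taken to be the one that gives the (R)-ketol. The sense of induction has to be confirmed on first use, and the (5aS,10bR) salt is used instead if it proves opposite.

**Route**

Step 1
Reactants: 1 1-(2,3,4-trihydroxyphenyl)ethanone (gallacetophenone); 2 1-bromo-3-methylbut-2-ene (prenyl bromide)
Product: 3 1-[2,3-dihydroxy-4-(3-methylbut-2-enyloxy)phenyl]ethanone
Conditions: 2 (1.05 equiv), K2CO3 (1.0 equiv), DMF, 0 °C to rt
Reagents that add atoms: none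
Why: Williamson ether synthesis under acidity control, in which one equivalent of carbonate ionises only the 4-OH (the most acidic phenol, para to the acetyl group) while the 2-OH is held in a hydrogen bond to the carbonyl, so the allylic bromide should alkylate O4.

Step 2
Reactants: 3 1-[2,3-dihydroxy-4-(3-methylbut-2-enyloxy)phenyl]ethanone
Product: 4 1-[2,3-bis(methoxymethoxy)-4-(3-methylbut-2-enyloxy)phenyl]ethanone
Conditions: NaH (2.1 equiv), MOMCl (2.3 equiv), DMF, 0 °C to rt
Reagents that add atoms: chloromethyl methyl ether, COCCl
Why: Williamson-type formation of two methoxymethyl ethers, in which NaH frees even the chelated 2-oxide and the reactive chloromethyl ether alkylates both phenoxides, while the ketone is not enolised at this stoichiometry and the allyl ether is inert.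

Step 3
Reactants: 4 1-[2,3-bis(methoxymethoxy)-4-(3-methylbut-2-enyloxy)phenyl]ethanone
Product: 6 1-[4-hydroxy-2,3-bis(methoxymethoxy)-5-(2-methylbut-3-en-2-yl)phenyl]ethanone, via ortho-dienone 5 (not isolated)
Conditions: PhNEt2, 190 °C, sealed tube, Ar
Reagents that add atoms: none
Why: Aromatic Claisen rearrangement, whose [3,3] shift can end productively only at C5 (the one ortho carbon that carries hydrogen), giving dienone 5 that tautomerises to the phenol with the allyl unit inverted to the 1,1-dimethylallyl group, while the basic solvent keeps the acetals intact.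

Step 4
Reactants: 6 1-[4-hydroxy-2,3-bis(methoxymethoxy)-5-(2-methylbut-3-en-2-yl)phenyl]ethanone
Product: 7 1-[4-methoxy-2,3-bis(methoxymethoxy)-5-(2-methylbut-3-en-2-yl)phenyl]ethanone
Conditions: MeI, K2CO3, DMF, rt, directly after step 3
Reagents that add atoms: iodomethane, CI
Why: Williamson methylation of a phenoxide that is acidified by the para acetyl group and is alkylated by the small electrophile despite its two ortho substituents, which removes the phenol before it can add to the neighbouring alkene.

Step 5
Reactants: 7 1-[4-methoxy-2,3-bis(methoxymethoxy)-5-(2-methylbut-3-en-2-yl)phenyl]ethanone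
Product: 9 2-bromo-1-[4-methoxy-2,3-bis(methoxymethoxy)-5-(2-methylbut-3-en-2-yl)phenyl]ethanone, via trimethylsilyl enol ether 8 (not isolated)
Conditions: LiN(SiMe3)2, THF, −78 °C; Me3SiCl; then NBS, −78 to 0 °C
Reagents that add atoms: N-bromosuccinimide, O=C1CCC(=O)N1Br; chlorotrimethylsilane, C[Si](C)(C)Cl (its silyl group is found in 8 only)
Why: Alpha-bromination of a ketone through its silyl enol ether, in which the acetyl methyl is the only enolisable position and the electron-rich enol ether takes up bromine from NBS far faster than the isolated monosubstituted alkene or the acyl-deactivated arene, without any HBr that could cleave the acetals.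

Step 6
Reactants: 10 2,4,6-trihydroxybenzaldehyde
Product: 11 2-hydroxy-4,6-bis(methoxymethoxy)benzaldehyde
Conditions: MOMCl (2.1 equiv), iPr2NEt, CH2Cl2, 0 °C to rt
Reagents that add atoms: chloromethyl methyl ether, COCCl
Why: Selective methoxymethyl ether formation, in which the 4-OH and one of the two equivalent ortho hydroxyls react under amine base and the last ortho OH, locked in a hydrogen bond to the formyl group, should stay free.

Step 7
Reactants: 9 2-bromo-1-[4-methoxy-2,3-bis(methoxymethoxy)-5-(2-methylbut-3-en-2-yl)phenyl]ethanone; 11 2-hydroxy-4,6-bis(methoxymethoxy)benzaldehyde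
Product: 12 2-{2-[4-methoxy-2,3-bis(methoxymethoxy)-5-(2-methylbut-3-en-2-yl)phenyl]-2-oxoethoxy}-4,6-bis(methoxymethoxy)benzaldehyde
Conditions: K2CO3, acetone, rt, short reaction time
Reagents that add atoms: none
Why: Williamson ether synthesis, in which the phenoxide of 11 displaces bromide from the very reactive primary alpha-bromo ketone at room temperature, where the following aldol condensation to a 2-aroylbenzofuran (Rap-Stoermer reaction) is slow.

Step 8
Reactants: 12 2-{2-[4-methoxy-2,3-bis(methoxymethoxy)-5-(2-methylbut-3-en-2-yl)phenyl]-2-oxoethoxy}-4,6-bis(methoxymethoxy)benzaldehyde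
Product: 13 (3R)-3-hydroxy-3-[4-methoxy-2,3-bis(methoxymethoxy)-5-(2-methylbut-3-en-2-yl)phenyl]-5,7-bis(methoxymethoxy)chroman-4-one
Conditions: (5aR,10bS)-2-(pentafluorophenyl)-5a,10b-dihydro-4H,6H-indeno[2,1-b][1,2,4]triazolo[4,3-d][1,4]oxazin-2-ium tetrafluoroborate (15 mol%), Et3N (15 mol%), toluene, rt, Ar
Reagents that add atoms: none
Why: Et3N frees the triazolylidene, which adds to the formyl carbon of 12; a proton shift gives the enaminol (Breslow intermediate), whose nucleophilic carbon (the future C4) attacks the tethered aryl ketone carbon (the future C3), and collapse of the adduct releases the carbene and the C4 ketone. The closest known reaction type is the carbene-catalysed enantioselective intramolecular crossed aldehyde-ketone benzoin reaction of 2-(2-aryl-2-oxoethoxy)benzaldehydes, which gives 3-aryl-3-hydroxychroman-4-ones. The pyranone ring (O1, C2, C3, C4, C4a, C8a) is closed in a 6-exo-trig mode through the new C3-C4 bond. The one new stereocenter, C3, is controlled by the catalyst alone: the indane-fused backbone of the carbene blocks one face of the enaminol, so that the ketone can approach with only one of its enantiotopic faces, and the antipode named in the assumption is chosen for 3R. The step needs chemoselectivity (acyl anion from the aldehyde only, no aldol closure to a benzofuran), and this is secured because only the formyl group has the hydrogen needed to form the enaminol, the ketone is held three atoms away by the O-CH2 tether, and the weak amine base does not enolise the aryloxymethyl ketone to a useful extent. The product is a tertiary ketol that does not revert easily, and the acetal ethers, the methyl ether and the terminal alkene are inert to carbene and base.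

Step 9
Reactants: 13 (3R)-3-hydroxy-3-[4-methoxy-2,3-bis(methoxymethoxy)-5-(2-methylbut-3-en-2-yl)phenyl]-5,7-bis(methoxymethoxy)chroman-4-one
Product: 14 (3R)-3-[2,3-dihydroxy-4-methoxy-5-(2-methylbut-3-en-2-yl)phenyl]-3,5,7-trihydroxychroman-4-one (CNP0205426.1)
Conditions: HCl (2 M in MeOH), 40 °C
Reagents that add atoms: none
Why: Acid-catalysed transacetalisation with methanol should remove the four methoxymethyl groups as dimethoxymethane, while the monosubstituted alkene on a quaternary carbon, the aryl methyl ether and the tertiary ketol (no enolisable hydrogen at C3, ionisation disfavoured by the adjacent carbonyl) are left intact and C3 keeps its configuration.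

**Compound list**

1 | 1-(2,3,4-trihydroxyphenyl)ethanone (gallacetophenone) | CC(=O)c1ccc(O)c(O)c1O | starting material
2 | 1-bromo-3-methylbut-2-ene (prenyl bromide) | CC(C)=CCBr | starting material
3 | 1-[2,3-dihydroxy-4-(3-methylbut-2-enyloxy)phenyl]ethanone | CC(=O)c1ccc(OCC=C(C)C)c(O)c1O | intermediate
4 | 1-[2,3-bis(methoxymethoxy)-4-(3-methylbut-2-enyloxy)phenyl]ethanone | CC(=O)c1ccc(OCC=C(C)C)c(OCOC)c1OCOC | intermediate
5 | rac-4-acetyl-2,3-bis(methoxymethoxy)-6-(2-methylbut-3-en-2-yl)cyclohexa-2,4-dien-1-one (ortho-dienone, not isolated) | CC(=O)C1=CC(C(C)(C)C=C)C(=O)C(OCOC)=C1OCOC | intermediate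
6 | 1-[4-hydroxy-2,3-bis(methoxymethoxy)-5-(2-methylbut-3-en-2-yl)phenyl]ethanone | CC(=O)c1cc(C(C)(C)C=C)c(O)c(OCOC)c1OCOC | intermediate
7 | 1-[4-methoxy-2,3-bis(methoxymethoxy)-5-(2-methylbut-3-en-2-yl)phenyl]ethanone | CC(=O)c1cc(C(C)(C)C=C)c(OC)c(OCOC)c1OCOC | intermediate
8 | {1-[4-methoxy-2,3-bis(methoxymethoxy)-5-(2-methylbut-3-en-2-yl)phenyl]ethenyloxy}trimethylsilane (silyl enol ether, not isolated) | C=C(O[Si](C)(C)C)c1cc(C(C)(C)C=C)c(OC)c(OCOC)c1OCOC | intermediate
9 | 2-bromo-1-[4-methoxy-2,3-bis(methoxymethoxy)-5-(2-methylbut-3-en-2-yl)phenyl]ethanone | O=C(CBr)c1cc(C(C)(C)C=C)c(OC)c(OCOC)c1OCOC | intermediate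
10 | 2,4,6-trihydroxybenzaldehyde | O=Cc1c(O)cc(O)cc1O | starting material
11 | 2-hydroxy-4,6-bis(methoxymethoxy)benzaldehyde | O=Cc1c(O)cc(OCOC)cc1OCOC | intermediate
12 | 2-{2-[4-methoxy-2,3-bis(methoxymethoxy)-5-(2-methylbut-3-en-2-yl)phenyl]-2-oxoethoxy}-4,6-bis(methoxymethoxy)benzaldehyde | O=Cc1c(OCC(=O)c2cc(C(C)(C)C=C)c(OC)c(OCOC)c2OCOC)cc(OCOC)cc1OCOC | intermediate
13 | (3R)-3-hydroxy-3-[4-methoxy-2,3-bis(methoxymethoxy)-5-(2-methylbut-3-en-2-yl)phenyl]-5,7-bis(methoxymethoxy)chroman-4-one | C=CC(C)(C)c1cc([C@@]2(O)COc3cc(OCOC)cc(OCOC)c3C2=O)c(OCOC)c(OCOC)c1OC | intermediate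
14 | (3R)-3-[2,3-dihydroxy-4-methoxy-5-(2-methylbut-3-en-2-yl)phenyl]-3,5,7-trihydroxychroman-4-one (CNP0205426.1) | C=CC(C)(C)c1cc([C@@]2(O)COc3cc(O)cc(O)c3C2=O)c(O)c(O)c1OC | target

**Step count**

Total: 9 steps. Longest linear sequence: 8 steps (steps 1, 2, 3, 4, 5, 7, 8, 9, from gallacetophenone); the ring A branch contributes step 6.

**Steps most likely to fail**

Step 8, the carbene-catalysed ring closure. The formyl group is flanked by two ortho oxygen substituents, so addition of the bulky chiral carbene may be slow. The ortho-substituted aryl ketone may also be attacked with poor enantiofacial selectivity, and a slow benzoin leaves time for the aldol closure to a benzofuran. The fallback gives up asymmetric induction and obtains the stereocenter by resolution. It sets out from 12, which is cyclised with the small achiral carbene generated from 2-(pentafluorophenyl)-6,7-dihydro-5H-pyrrolo[2,1-c][1,2,4]triazol-2-ium tetrafluoroborate and Et3N in toluene. This should give the racemic ketol rac-3-hydroxy-3-[4-methoxy-2,3-bis(methoxymethoxy)-5-(2-methylbut-3-en-2-yl)phenyl]-5,7-bis(methoxymethoxy)chroman-4-one F1. The enantiomers of F1 are then separated by preparative chromatography on a chiral stationary phase (amylose tris(3,5-dimethylphenylcarbamate)). The (R)-enantiomer is 13, where the route is rejoined.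

Step 3, the Claisen rearrangement. At the temperature that the acyl-substituted aryl ether needs, the first-formed ortho-(1,1-dimethylallyl)phenol may react on, either by abnormal Claisen rearrangement or by addition of its hydroxyl group to the new alkene. The fallback never liberates this phenol. It sets out from 4, which is rearranged in PhNEt2 at 190 °C in the presence of Ac2O and NaOAc, so that the phenoxide is acetylated as it forms. This should give 4-acetyl-2,3-bis(methoxymethoxy)-6-(2-methylbut-3-en-2-yl)phenyl acetate F2. Methanolysis of the acetate with K2CO3 in MeOH, followed by MeI in the same flask, converts F2 directly into the methyl ether 7, where the route is rejoined; compound 6 is bypassed.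

Step 9, the final deprotection. Once ring B is freed, the acid may ionise the tertiary benzylic C3–OH and cause dehydration to the isoflavone, and formaldehyde equivalents may alkylate the electron-rich ring A. The fallback moves the acid treatment ahead of the ring closure and ends with a fluoride-labile protecting group. It sets out from 12, whose four methoxymethyl groups are removed with HCl in MeOH while no ketol is yet present, giving 2-{2-[2,3-dihydroxy-4-methoxy-5-(2-methylbut-3-en-2-yl)phenyl]-2-oxoethoxy}-4,6-dihydroxybenzaldehyde F3. Silylation with t-BuMe2SiCl and imidazole in DMF gives the tetrakis(tert-butyldimethylsilyl) ether of that keto aldehyde F4. The carbene-catalysed cyclisation of step 8, under the same conditions, should then give (3R)-3-hydroxy-3-[2,3-bis(tert-butyldimethylsilyloxy)-4-methoxy-5-(2-methylbut-3-en-2-yl)phenyl]-5,7-bis(tert-butyldimethylsilyloxy)chroman-4-one F5. Desilylation with Et3N·3HF in THF at 0 °C to rt, nearly neutral conditions that spare the ketol, returns to the route at 14.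

Further compounds
F1 | step 8 | rac-3-hydroxy-3-[4-methoxy-2,3-bis(methoxymethoxy)-5-(2-methylbut-3-en-2-yl)phenyl]-5,7-bis(methoxymethoxy)chroman-4-one | C=CC(C)(C)c1cc(C2(O)COc3cc(OCOC)cc(OCOC)c3C2=O)c(OCOC)c(OCOC)c1OC
F2 | step 3 | 4-acetyl-2,3-bis(methoxymethoxy)-6-(2-methylbut-3-en-2-yl)phenyl acetate | CC(=O)Oc1c(C(C)(C)C=C)cc(C(C)=O)c(OCOC)c1OCOC
F3 | step 9 | 2-{2-[2,3-dihydroxy-4-methoxy-5-(2-methylbut-3-en-2-yl)phenyl]-2-oxoethoxy}-4,6-dihydroxybenzaldehyde | O=Cc1c(OCC(=O)c2cc(C(C)(C)C=C)c(OC)c(O)c2O)cc(O)cc1O
F4 | step 9 | 2-{2-[2,3-bis(tert-butyldimethylsilyloxy)-4-methoxy-5-(2-methylbut-3-en-2-yl)phenyl]-2-oxoethoxy}-4,6-bis(tert-butyldimethylsilyloxy)benzaldehyde | O=Cc1c(OCC(=O)c2cc(C(C)(C)C=C)c(OC)c(O[Si](C)(C)C(C)(C)C)c2O[Si](C)(C)C(C)(C)C)cc(O[Si](C)(C)C(C)(C)C)cc1O[Si](C)(C)C(C)(C)C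
F5 | step 9 | (3R)-3-hydroxy-3-[2,3-bis(tert-butyldimethylsilyloxy)-4-methoxy-5-(2-methylbut-3-en-2-yl)phenyl]-5,7-bis(tert-butyldimethylsilyloxy)chroman-4-one | C=CC(C)(C)c1cc([C@@]2(O)COc3cc(O[Si](C)(C)C(C)(C)C)cc(O[Si](C)(C)C(C)(C)C)c3C2=O)c(O[Si](C)(C)C(C)(C)C)c(O[Si](C)(C)C(C)(C)C)c1OC
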